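**Retrosynthetic overview**

1. Target ⇒ global O-debenzylation ⇒ 3-O-ester ⇒ tetra-O-benzyl-(−)-epicatechin + O-benzylvanillic acid.
2. cis-Flavan-3-ol ⇒ (2R)-flavan-3-one; hydride delivered anti to the C2 aryl sets C3.
3. Key C–C disconnection C4–C4a: flavan-3-one ⇒ (S)-aryl propargyl ether. Forward, alkyne oxidation gives an α-oxo gold carbene (an enolonium equivalent, electrophilic ketone α-carbon) that is captured by the nucleophilic ring A carbon.
4. O1–C2 disconnection: aryl propargyl ether ⇒ racemic propargylic acetate + 3,5-bis(benzyloxy)phenol; a copper-catalysed enantioconvergent propargylic etherification sets C2.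
5. Propargylic acetate ⇒ 3,4-bis(benzyloxy)benzaldehyde + ethynylmagnesium bromide. Rings A and B are bought; ring C is the only ring formed (O1–C2 first, C4–C4a last).

Assumption: 3,5-bis(benzyloxy)phenol and 4-(benzyloxy)-3-methoxybenzoic acid are bought as catalogue compounds, and (R,R)-Ph-pybox is written as the ligand antipode giving the (S)-ether, which must be confirmed on the first run (the mirror-image ligand is equally available).

**Route**

Step 1
Reactants: 1 3,4-bis(benzyloxy)benzaldehyde; 2 ethynylmagnesium bromide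
Product: 4 rac-1-[3,4-bis(benzyloxy)phenyl]prop-2-yn-1-yl acetate, via bromomagnesium propargylic alkoxide 3 (not isolated)
Conditions: HC≡CMgBr (1.3 equiv), THF, 0 °C; then Ac2O (2 equiv), 0 °C to rt
Reagents that add atoms: acetic anhydride, CC(=O)OC(C)=O
Why: Grignard 1,2-addition of the alkynyl nucleophile to the non-enolisable aldehyde gives alkoxide 3, which is O-acetylated in the same flask; the new stereocentre is left racemic because it is erased and reset in step 2.

Step 2
Reactants: 4 rac-1-[3,4-bis(benzyloxy)phenyl]prop-2-yn-1-yl acetate; 5 3,5-bis(benzyloxy)phenol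
Product: 6 (S)-1,2-bis(benzyloxy)-4-{1-[3,5-bis(benzyloxy)phenoxy]prop-2-yn-1-yl}benzene
Conditions: CuOTf·½C6H6 (5 mol %), (R,R)-Ph-pybox (6 mol %), i-Pr2NEt (1.5 equiv), THF, 0 °C
Reagents that add atoms: none
Why: Copper-catalysed enantioselective propargylic substitution (etherification), in which ionisation of the copper acetylide of either enantiomer of 4 erases the stereocentre and the phenoxide of 5 adds at the propargylic carbon inside the chiral pybox pocket, setting the future C2 as (S) (this becomes 2R in the flavan because the priority order changes), while the symmetric ring A phenol can give only one O-alkylation product.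

Step 3
Reactants: 6 (S)-1,2-bis(benzyloxy)-4-{1-[3,5-bis(benzyloxy)phenoxy]prop-2-yn-1-yl}benzene
Product: 8 (2R)-5,7-bis(benzyloxy)-2-[3,4-bis(benzyloxy)phenyl]chroman-3-one, via α-oxo gold carbene 7 (not isolated)
Conditions: Me4tBuXPhosAuNTf2 (5 mol %), 2,6-dichloropyridine N-oxide (1.3 equiv, slow addition), ClCH2CH2Cl (0.05 M), rt
Reagents that add atoms: 2,6-dichloropyridine N-oxide, [O-][n+]1c(Cl)cccc1Cl
Why: Gold-catalysed alkyne oxidation, in which the N-oxide oxygen adds to the internal carbon of the gold-activated terminal alkyne and 2,6-dichloropyridine leaves to give α-oxo gold carbene 7, an enolonium (α-keto cation) equivalent whose electrophilic C4 is attacked by the ortho carbon of the phloroglucinol-type ring A (Friedel–Crafts-type six-membered closure, both ortho positions equivalent) to forge C4–C4a with reversed polarity at the ketone α-carbon; C2 is not involved and the non-basic pyridine by-product does not epimerise it.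

Step 4
Reactants: 8 (2R)-5,7-bis(benzyloxy)-2-[3,4-bis(benzyloxy)phenyl]chroman-3-one
Product: 9 (2R,3R)-5,7-bis(benzyloxy)-2-[3,4-bis(benzyloxy)phenyl]chroman-3-ol (tetra-O-benzyl-(−)-epicatechin)
Conditions: LiBH(s-Bu)3 (1.5 equiv), LiBr, THF, −78 °C; then H2O
Reagents that add atoms: none
Why: Substrate-controlled bulky-hydride reduction, in which LiBH(s-Bu)3 attacks the C3 carbonyl from the face opposite the C2 aryl group to give the axial 3-OH cis to the aryl, i.e. (2R,3R), and the low temperature keeps C2 from enolising.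

Step 5
Reactants: 9 (2R,3R)-5,7-bis(benzyloxy)-2-[3,4-bis(benzyloxy)phenyl]chroman-3-ol; 10 4-(benzyloxy)-3-methoxybenzoic acid
Product: 11 (2R,3R)-5,7-bis(benzyloxy)-2-[3,4-bis(benzyloxy)phenyl]chroman-3-yl 4-(benzyloxy)-3-methoxybenzoate
Conditions: DCC (2 equiv), DMAP (0.5 equiv), CH2Cl2, rt
Reagents that add atoms: none
Why: Steglich esterification acylates the hindered axial 3-OH under neutral conditions, so neither C2 nor C3 is touched.

Step 6
Reactants: 11 (2R,3R)-5,7-bis(benzyloxy)-2-[3,4-bis(benzyloxy)phenyl]chroman-3-yl 4-(benzyloxy)-3-methoxybenzoate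
Product: 12 (2R,3R)-2-(3,4-dihydroxyphenyl)-5,7-dihydroxychroman-3-yl 4-hydroxy-3-methoxybenzoate ((−)-epicatechin 3-O-vanillate, CNP0302437.1)
Conditions: H2 (1 atm), Pd(OH)2/C, THF/MeOH 1:1, rt
Reagents that add atoms: none
Why: Catalytic hydrogenolysis removes all five benzyl ethers at once while the ester, the aryl methyl ether and the cyclic C2–O bond survive in neutral medium, so both stereocentres are retained.

**Compound list**

1 | 3,4-bis(benzyloxy)benzaldehyde | O=Cc1ccc(OCc2ccccc2)c(OCc2ccccc2)c1 | starting material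
2 | ethynylmagnesium bromide | C#C[Mg]Br | starting material
3 | bromomagnesium 1-[3,4-bis(benzyloxy)phenyl]prop-2-yn-1-olate (racemic) | C#CC(O[Mg]Br)c1ccc(OCc2ccccc2)c(OCc2ccccc2)c1 | intermediate (not isolated)
4 | rac-1-[3,4-bis(benzyloxy)phenyl]prop-2-yn-1-yl acetate | CC(=O)OC(C#C)c1ccc(OCc2ccccc2)c(OCc2ccccc2)c1 | intermediate
5 | 3,5-bis(benzyloxy)phenol | Oc1cc(OCc2ccccc2)cc(OCc2ccccc2)c1 | starting material
6 | (S)-1,2-bis(benzyloxy)-4-{1-[3,5-bis(benzyloxy)phenoxy]prop-2-yn-1-yl}benzene | C#C[C@H](Oc1cc(OCc2ccccc2)cc(OCc2ccccc2)c1)c1ccc(OCc2ccccc2)c(OCc2ccccc2)c1 | intermediate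
7 | [(R)-3-(3,5-bis(benzyloxy)phenoxy)-3-(3,4-bis(benzyloxy)phenyl)-2-oxopropylidene](Me4tBuXPhos)gold triflimide (α-oxo gold carbene) | O=C(C=[Au][P+](C(C)(C)C)(C(C)(C)C)c1c(C)c(C)c(C)c(C)c1-c1c(C(C)C)cc(C(C)C)cc1C(C)C)[C@H](Oc1cc(OCc2ccccc2)cc(OCc2ccccc2)c1)c1ccc(OCc2ccccc2)c(OCc2ccccc2)c1.[N-](S(=O)(=O)C(F)(F)F)S(=O)(=O)C(F)(F)F | intermediate (not isolated)
8 | (2R)-5,7-bis(benzyloxy)-2-[3,4-bis(benzyloxy)phenyl]chroman-3-one | O=C1Cc2c(OCc3ccccc3)cc(OCc3ccccc3)cc2O[C@@H]1c1ccc(OCc2ccccc2)c(OCc2ccccc2)c1 | intermediate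
9 | (2R,3R)-5,7-bis(benzyloxy)-2-[3,4-bis(benzyloxy)phenyl]chroman-3-ol | O[C@@H]1Cc2c(OCc3ccccc3)cc(OCc3ccccc3)cc2O[C@@H]1c1ccc(OCc2ccccc2)c(OCc2ccccc2)c1 | intermediate
10 | 4-(benzyloxy)-3-methoxybenzoic acid | COc1cc(C(=O)O)ccc1OCc1ccccc1 | starting material
11 | (2R,3R)-5,7-bis(benzyloxy)-2-[3,4-bis(benzyloxy)phenyl]chroman-3-yl 4-(benzyloxy)-3-methoxybenzoate | COc1cc(C(=O)O[C@@H]2Cc3c(OCc4ccccc4)cc(OCc4ccccc4)cc3O[C@@H]2c2ccc(OCc3ccccc3)c(OCc3ccccc3)c2)ccc1OCc1ccccc1 | intermediate
12 | (2R,3R)-2-(3,4-dihydroxyphenyl)-5,7-dihydroxychroman-3-yl 4-hydroxy-3-methoxybenzoate | COc1cc(C(=O)O[C@@H]2Cc3c(O)cc(O)cc3O[C@@H]2c2ccc(O)c(O)c2)ccc1O | target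

**Step count and risks**

Total steps: 6. Longest linear sequence: 6 (1 → 4 → 6 → 8 → 9 → 11 → 12).

Step 3 is the most likely to fail. The very electron-rich ring A may add directly to the gold-activated alkyne (six-membered hydroarylation to the flav-3-ene) before oxidation. The carbene may also be captured by ring B (five-membered closure) or over-oxidised, and the doubly activated C2–O bond may ionise. The fallback keeps the same C4–C4a bond and the same polarity but replaces the carbene by a saturated α-halo ketone electrophile. It sets out from 6, which is brominated at the alkyne terminus (N-bromosuccinimide, AgNO3 cat., acetone) to the bromoalkyne (R)-1,2-bis(benzyloxy)-4-{1-[3,5-bis(benzyloxy)phenoxy]-3-bromoprop-2-yn-1-yl}benzene F1 (same spatial arrangement as 6; only the descriptor changes because bromoethynyl outranks aryl). Hydration of the haloalkyne ((XPhos)AuNTf2 cat., H2O, ClCH2CH2Cl, rt) gives the α-bromomethyl ketone (R)-1-bromo-3-[3,5-bis(benzyloxy)phenoxy]-3-[3,4-bis(benzyloxy)phenyl]propan-2-one F2. This is closed by intramolecular Friedel–Crafts alkylation of ring A in (CF3)2CHOH with solid NaHCO3 at 40 °C, and the route is rejoined at 8.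

Step 2 is the second risk. The electron-rich aryl group favours a background, non-selective ionisation that would lower the ee, and the sense of induction is unverified for this substrate pair. The fallback moves the stereocontrol from C–O bond formation to a late dynamic reduction. It sets out from 4 and 5, which are coupled with the same copper salt and achiral 2,2'-bipyridine to the racemic ether rac-1,2-bis(benzyloxy)-4-{1-[3,5-bis(benzyloxy)phenoxy]prop-2-yn-1-yl}benzene F3. Cyclisation as in step 3 gives the racemic ketone rac-5,7-bis(benzyloxy)-2-[3,4-bis(benzyloxy)phenyl]chroman-3-one F4. This is reduced under asymmetric transfer hydrogenation with dynamic kinetic resolution (the RuCl(p-cymene)(TsDPEN) antipode that gives the (2R,3R) product, chosen by screening; HCO2H/Et3N 5:2, rt). C2 equilibrates through the enol while hydride is delivered to one enantiomer anti to the aryl group, which gives the cis (2R,3R) alcohol and rejoins the route at 9. This reduction is untested on flavan-3-ones and is a proposal by analogy with 2-aryl cyclic ketones.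

Step 4 is the third risk. The basic hydride may enolise C2 and erode ee, or the cis:trans ratio may be insufficient. The fallback sets C3 by alkene hydrogenation instead of carbonyl reduction. It sets out from 8 and 10. Acid 10 is converted with (COCl)2 and DMF cat. into 4-(benzyloxy)-3-methoxybenzoyl chloride F5. Ketone 8 is deprotonated kinetically at the C4 methylene (KN(SiMe3)2, THF, −78 °C) and O-acylated with F5 to the enol ester (2R)-5,7-bis(benzyloxy)-2-[3,4-bis(benzyloxy)phenyl]-2H-chromen-3-yl 4-(benzyloxy)-3-methoxybenzoate F6. Hydrogenation (H2, Pd(OH)2/C, THF/MeOH) adds hydrogen to C3=C4 from the face opposite the C2 aryl group, the cis outcome long known for hydrogenation of flav-3-en-3-ol derivatives. The same operation removes the benzyl groups, so the route is rejoined directly at 12.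

**Further compounds**

F1 | step 3 | (R)-1,2-bis(benzyloxy)-4-{1-[3,5-bis(benzyloxy)phenoxy]-3-bromoprop-2-yn-1-yl}benzene | BrC#C[C@H](Oc1cc(OCc2ccccc2)cc(OCc2ccccc2)c1)c1ccc(OCc2ccccc2)c(OCc2ccccc2)c1
F2 | step 3 | (R)-1-bromo-3-[3,5-bis(benzyloxy)phenoxy]-3-[3,4-bis(benzyloxy)phenyl]propan-2-one | BrCC(=O)[C@H](Oc1cc(OCc2ccccc2)cc(OCc2ccccc2)c1)c1ccc(OCc2ccccc2)c(OCc2ccccc2)c1
F3 | step 2 | rac-1,2-bis(benzyloxy)-4-{1-[3,5-bis(benzyloxy)phenoxy]prop-2-yn-1-yl}benzene | C#CC(Oc1cc(OCc2ccccc2)cc(OCc2ccccc2)c1)c1ccc(OCc2ccccc2)c(OCc2ccccc2)c1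
F4 | step 2 | rac-5,7-bis(benzyloxy)-2-[3,4-bis(benzyloxy)phenyl]chroman-3-one | O=C1Cc2c(OCc3ccccc3)cc(OCc3ccccc3)cc2OC1c1ccc(OCc2ccccc2)c(OCc2ccccc2)c1
F5 | step 4 | 4-(benzyloxy)-3-methoxybenzoyl chloride | COc1cc(C(=O)Cl)ccc1OCc1ccccc1
F6 | step 4 | (2R)-5,7-bis(benzyloxy)-2-[3,4-bis(benzyloxy)phenyl]-2H-chromen-3-yl 4-(benzyloxy)-3-methoxybenzoate | COc1cc(C(=O)OC2=Cc3c(OCc4ccccc4)cc(OCc4ccccc4)cc3O[C@@H]2c2ccc(OCc3ccccc3)c(OCc3ccccc3)c2)ccc1OCc1ccccc1
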